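**Retrosynthetic overview**

1. The target (31) ⇐ SN2 displacement with inversion at C3 of the allylic bromide 27 by a protected hydroperoxide ⇐ tertiary allylic alcohol 26 ⇐ 1,2-addition of the C16 organocerium from iodide 23 (rings A/B) to the C14 bicyclic enone 13 (rings C/D). Numbering of the carbobicycle: C1 side chain, C2 methyl, C3 OOH, C4a/C8a ring fusion, C5 carbinol, C8 gem-dimethyl.
2. Rings C/D: ring C is (S)-carvone, whose C5 becomes C4a. Ring D (C4a–C5–C6–C7–C8–C8a) is closed last by a Prins cyclization that forms C6–C7 between the terminal CH2 of the carvone isopropenyl group and a non-enolisable aldehyde on the quaternary C8. The aldehyde side chain is installed at C6 of carvone by nitroalkene Michael addition, kinetic protonation (cis) and Nef reaction.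
3. Enabling feature: in ring D the tertiary carbinol C5 with its methyl group is the Markovnikov hydration site of an isopropenyl group and lies 1,3 to C7, which is flanked by the quaternary C8. The unit C5(OH)(CH3)–C6H2–C7 is therefore a Prins retron, and its alkene half is native to carvone.
4. Rings A/B: one epoxide-opening cascade of the (7S,8S,11S)-diepoxy homofarnesoate 17 forms the oxepane ring A, then the cyclohexane ring B, then a lactone that holds the C7 oxygen and the two linker carbons. Ester 17 comes from (2E,6E)-farnesol by Shi epoxidation and palladium-catalysed carbonylation.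
5. Order of ring formation: ring C (chiral pool) → ring D (key step); ring A → ring B (one cascade); the halves are joined at the C1–CH2 bond.

Key step: step 3

Assumption: the enantiomer of the D-fructose-derived Shi ketone and 2-methyl-1-nitroprop-1-ene are taken as purchasable; the carbinol centre C7 of 9–11 and C1 of 26 are drawn without configuration because both epimers converge.

**Route**

Step 1
Reactants: 1 (S)-(+)-carvone; 2 2-methyl-1-nitroprop-1-ene
Product: 6 (5S,6R)-2-methyl-6-(2-methyl-1-nitropropan-2-yl)-5-(prop-1-en-2-yl)cyclohex-2-en-1-one (side chain cis to isopropenyl), via lithium dienolate 3 (not isolated), via trans-adduct lithium nitronate 4 (not isolated), via dilithium enolate–nitronate 5 (not isolated)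
Conditions: LiN(iPr)2 (1.05 equiv), THF, −78 °C; 2, −78 °C; LiN(iPr)2 (1.2 equiv), −78 °C; AcOH (excess) in THF, −78 °C
Reagents that add atoms: none
Why: Michael addition of the kinetic cross-conjugated enolate to the nitroalkene should build the quaternary carbon trans to the isopropenyl group, and re-enolisation followed by kinetic protonation should correct C6, because A(1,2) strain against the new tert-alkyl group forces the C5 isopropenyl group axial and the proton enters anti to it, which leaves the side chain cis.

Step 2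
Reactants: 6 cis nitro ketone
Product: 8 2-methyl-2-[(1R,6S)-3-methyl-2-oxo-6-(prop-1-en-2-yl)cyclohex-3-en-1-yl]propanal, via sodium nitronate 7 (not isolated)
Conditions: NaOMe (1.0 equiv), MeOH, 0 °C; then aq. TiCl3, NH4OAc (pH 5–6), THF, 0 °C to rt
Reagents that add atoms: water, O
Why: Nef reaction in its reductive TiCl3 variant, in which the nitronate is reduced to the imine and hydrolysed to the aldehyde under buffered conditions that should leave the epimerisable C6 centre, the enone and the isopropenyl group untouched.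

Step 3
Reactants: 8 cis keto aldehyde
Product: 10 (4aS,5S,8aR)-5,7-dihydroxy-2,5,8,8-tetramethyl-4a,5,6,7,8,8a-hexahydronaphthalen-1(4H)-one (cis-fused), via C5 trifluoroacetate 9 (not isolated)
Conditions: CF3CO2H (10 equiv), CH2Cl2, −40 to 0 °C; then NaHCO3, MeOH–H2O, 0 °C
Reagents that add atoms: trifluoroacetic acid (oxygen of the C5 hydroxyl), OC(=O)C(F)(F)F
Why: Trifluoroacetic acid protonates the aldehyde, the terminal CH2 of the cis-disposed isopropenyl group attacks the carbonyl carbon (C6–C7 bond), and the tertiary C5 cation is captured by trifluoroacetate, which the bicarbonate work-up cleaves at the acyl–oxygen bond to leave the tertiary alcohol. The closest known reaction type is the acid-mediated Prins cyclization of alkenyl aldehydes with oxygen capture of the tertiary cation (citronellal to p-menthane-3,8-diol), here in the type 2 carbonyl-ene topology with the tether on the central alkene carbon. Ring D closes 6-endo-trig with respect to the alkene (C5 and C6 both enter the ring) and 6-exo-trig with respect to the carbonyl group. The new C5 stereocentre is set by capture of the cation on the convex α face of the cis-fused bicycle, while the C7 carbinol centre is not controlled and is erased in steps 4 and 5; the cis ring fusion is inherited from 8. The step needs Markovnikov regioselectivity (six- over five-membered ring), secured because only attack through CH2 gives a tertiary cation; it needs chemoselectivity for the aldehyde and the isopropenyl group over the enone, secured by their higher electrophilicity and nucleophilicity; and it needs configurational integrity at C8a, secured by low temperature and the absence of base.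

Step 4
Reactants: 10 cis-fused diol
Product: 11 O-phenyl thionocarbonate of the C7 hydroxyl of 10
Conditions: PhOC(S)Cl (1.3 equiv), pyridine, DMAP (cat.), CH2Cl2, 0 °C to rt
Reagents that add atoms: O-phenyl chlorothionoformate, S=C(Cl)Oc1ccccc1
Why: Thioacylation (first half of the Barton–McCombie deoxygenation) should take place only at the secondary hydroxyl, the tertiary C5 hydroxyl being too hindered, under non-enolising conditions that keep the cis ring fusion.

Step 5
Reactants: 11 thionocarbonate
Product: 12 (4aS,5S,8aR)-5-hydroxy-2,5,8,8-tetramethyl-4a,5,6,7,8,8a-hexahydronaphthalen-1(4H)-one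
Conditions: Bu3SnH, AIBN (cat.), toluene, 80 °C
Reagents that add atoms: none
Why: Barton–McCombie radical deoxygenation should convert both C7 epimers into the same CH2 group under neutral conditions that do not touch the enone or the ring fusion.

Step 6
Reactants: 12 hydroxy enone
Product: 13 5-O-triethylsilyl ether of 12
Conditions: Et3SiOTf, 2,6-lutidine, CH2Cl2, −78 °C
Reagents that add atoms: triethylsilyl trifluoromethanesulfonate, CC[Si](CC)(CC)OS(=O)(=O)C(F)(F)F
Why: Silylation of the tertiary alcohol with a silyl triflate and a hindered weak base removes the acidic proton ahead of the organometallic step without enolising the ketone.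

Step 7
Reactants: 14 (2E,6E)-farnesol
Product: 15 (2E,6E)-farnesyl methyl carbonate
Conditions: ClCO2Me, pyridine, CH2Cl2, 0 °C
Reagents that add atoms: methyl chloroformate, COC(=O)Cl
Why: Acylation of the primary allylic alcohol gives a carbonate that deactivates the 2,3-alkene for step 8 and serves as leaving group for step 9.

Step 8
Reactants: 15 farnesyl methyl carbonate
Product: 16 (2E,6S,7S,10S)-6,7:10,11-diepoxy-3,7,11-trimethyldodec-2-en-1-yl methyl carbonate
Conditions: enantiomer of the D-fructose-derived Shi ketone (0.3 equiv), Oxone (2KHSO5·KHSO4·K2SO4), K2CO3, Bu4NHSO4, MeCN–CH2(OMe)2–aq. buffer (pH 10.5), 0 °C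
Reagents that add atoms: potassium peroxymonosulfate (Oxone), [K+].OOS(=O)(=O)[O-]
Why: Shi epoxidation, in which the chiral dioxirane should epoxidise the two electron-rich trisubstituted alkenes through its spiro transition state to set the 6S,7S and 10S centres, while the allylic carbonate deactivates the 2,3-alkene.

Step 9
Reactants: 16 diepoxy carbonate
Product: 17 methyl (3E,7S,8S,11S)-7,8:11,12-diepoxy-4,8,12-trimethyltridec-3-enoate
Conditions: Pd(OAc)2 (5 mol %), PPh3 (10 mol %), CO (10 atm), MeOH, 50 °C
Reagents that add atoms: carbon monoxide, [C-]#[O+]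
Why: Palladium-catalysed decarboxylative carbonylation of an allylic carbonate, in which zerovalent palladium ionises the carbonate, CO inserts at the unsubstituted allyl terminus and the liberated methoxide gives the E β,γ-unsaturated ester, should leave the non-allylic epoxides untouched.

Step 10
Reactants: 17 diepoxy ester
Product: 19 γ-lactone of [(3S,5aS,6S,7S,9aS)-7-hydroxy-2,2,5a,7-tetramethyl-3-(trimethylsilyloxy)decahydro-1-benzoxepin-6-yl]acetic acid, via O-methyl lactonium triflate 18 (not isolated)
Conditions: Me3SiOTf (1.1 equiv), 2,6-di-tert-butyl-4-methylpyridine, CH2Cl2, −78 °C; then aq. NaHCO3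
Reagents that add atoms: trimethylsilyl trifluoromethanesulfonate, C[Si](C)(C)OS(=O)(=O)C(F)(F)F; water (lactone carbonyl oxygen), O
Why: Lewis acid-promoted epoxide-opening cascade (tandem oxa- and carbacyclization) in which the silylated terminal epoxide is opened at its tertiary carbon by the internal epoxide oxygen (ring A), the resulting epoxonium ion is opened with inversion at its tertiary carbon by the E alkene through a chair transition state (ring B) and the tertiary cation is trapped anti by the ester carbonyl, so that the three epoxide centres and the alkene geometry should translate into all five stereocentres.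

Step 11
Reactants: 19 silyloxy lactone
Product: 20 (3S,5aS,6S,7S,9aS)-6-(2-hydroxyethyl)-2,2,5a,7-tetramethyldecahydro-1-benzoxepine-3,7-diol
Conditions: LiAlH4, THF, 0 °C to rt; then 1 M HCl, 0 °C
Reagents that add atoms: none
Why: Hydride reduction of the lactone gives the primary and the tertiary alcohol without touching a stereocentre, and the acidic work-up cleaves the trimethylsilyl ether.

Step 12
Reactants: 20 triol
Product: 22 2-[(3S,5aS,6S,7S,9aS)-2,2,5a,7-tetramethyl-3,7-bis(triethylsilyloxy)decahydro-1-benzoxepin-6-yl]ethanol, via tris-triethylsilyl ether 21 (not isolated)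
Conditions: Et3SiOTf (3.5 equiv), 2,6-lutidine, CH2Cl2, −78 to 0 °C; then PPTS (cat.), MeOH–CH2Cl2, −10 °C
Reagents that add atoms: triethylsilyl trifluoromethanesulfonate, CC[Si](CC)(CC)OS(=O)(=O)C(F)(F)F
Why: Exhaustive silylation followed by selective methanolysis of the least hindered primary silyl ether blocks the tertiary C7 hydroxyl before the primary carbon is activated, which prevents closure to a cyclic ether.

Step 13
Reactants: 22 primary alcohol
Product: 23 (3S,5aS,6S,7S,9aS)-6-(2-iodoethyl)-2,2,5a,7-tetramethyl-3,7-bis(triethylsilyloxy)decahydro-1-benzoxepine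
Conditions: I2, PPh3, imidazole, CH2Cl2, 0 °C
Reagents that add atoms: iodine, II
Why: Appel-type iodination of the primary alcohol through its alkoxyphosphonium salt proceeds at a carbon that bears no stereocentre.

Step 14
Reactants: 23 iodide; 13 silyl-protected bicyclic enone
Product: 26 (4aS,5S,8aR)-1-{2-[(3S,5aS,6S,7S,9aS)-2,2,5a,7-tetramethyl-3,7-bis(triethylsilyloxy)decahydro-1-benzoxepin-6-yl]ethyl}-2,5,8,8-tetramethyl-5-(triethylsilyloxy)-1,4,4a,5,6,7,8,8a-octahydronaphthalen-1-ol, via alkyllithium 24 (not isolated), via organocerium dichloride 25 (not isolated)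
Conditions: t-BuLi (2.1 equiv), Et2O–pentane, −78 °C; CeCl3 (anhydrous), THF, −78 °C; then 13, −78 to −40 °C; aq. NH4Cl
Reagents that add atoms: none
Why: Iodine–lithium exchange and transmetalation give a weakly basic organocerium reagent that should add 1,2 to the hindered, enolisable enone without epimerising C8a, and the configuration of the new carbinol carbon is irrelevant because it becomes trigonal in step 15.

Step 15
Reactants: 26 tertiary allylic alcohol
Product: 27 (3S,4aS,5S,8aR)-3-bromo analogue with C1=C2 double bond, i.e. the 3α-allylic bromide that carries the three triethylsilyl ethers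
Conditions: Me3SiBr (1.2 equiv), CH2Cl2, −78 °C
Reagents that add atoms: bromotrimethylsilane, C[Si](C)(C)Br
Why: Ionisation of the silylated tertiary allylic alcohol and capture of the allyl cation by bromide at the less hindered secondary terminus (allylic transposition to the tetrasubstituted alkene) should give the pseudoaxial α-bromide, since bromide enters axially on the convex face and ion-pair return funnels any β-epimer to the isomer that avoids A(1,2) strain with the C2 methyl group.

Step 16
Reactants: 28 2,3-dimethylbut-2-ene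
Product: 29 2-methoxyprop-2-yl hydroperoxide
Conditions: O3, MeOH–CH2Cl2, −78 °C
Reagents that add atoms: ozone, [O-][O+]=O; methanol, CO
Why: Ozonolysis in methanol, in which the carbonyl oxide from the symmetrical alkene is trapped by the solvent (Criegee mechanism), gives the acetal-protected hydrogen peroxide nucleophile.

Step 17
Reactants: 27 allylic bromide; 29 2-methoxyprop-2-yl hydroperoxide
Product: 30 (3R)-3-[(2-methoxypropan-2-yl)peroxy] compound (tris-triethylsilyl ether of the target skeleton)
Conditions: CsOH·H2O (1.2 equiv), DMF, 0 °C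
Reagents that add atoms: none
Why: SN2 alkylation of the caesium peroxide anion by the secondary allylic bromide should invert C3, because attack anti to the pseudoaxial C–Br bond places the O–O unit on the β face, and SN2′ attack is blocked at the tetrasubstituted C1.

Step 18
Reactants: 30 peroxyketal
Product: 31 target
Conditions: HF·pyridine, THF–H2O, 0 °C to rt
Reagents that add atoms: none
Why: Acidic fluoride should cleave the three silyl ethers and hydrolyse the peroxyketal in one operation without touching a stereocentre or the allylic hydroperoxide.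

**Compound list**

1 | (S)-(+)-carvone, (5S)-2-methyl-5-(prop-1-en-2-yl)cyclohex-2-en-1-one | O=C1C(C)=CC[C@@H](C1)C(C)=C | starting material
2 | 2-methyl-1-nitroprop-1-ene | CC(C)=C[N+](=O)[O-] | starting material
3 | lithium C1–C6 dienolate of carvone | CC1=CC[C@@H](C=C1[O-])C(C)=C.[Li+] | intermediate
4 | lithium nitronate of the trans (5S,6S) Michael adduct | O=C1C(C)=CC[C@H](C(C)=C)[C@H]1C(C)(C)C=[N+]([O-])[O-].[Li+] | intermediate
5 | dilithium enolate–nitronate (C6 trigonal) | CC1=CC[C@H](C(C)=C)C(C(C)(C)C=[N+]([O-])[O-])=C1[O-].[Li+].[Li+] | intermediate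
6 | (5S,6R)-2-methyl-6-(2-methyl-1-nitropropan-2-yl)-5-(prop-1-en-2-yl)cyclohex-2-en-1-one | O=C1C(C)=CC[C@H](C(C)=C)[C@@H]1C(C)(C)C[N+](=O)[O-] | intermediate
7 | sodium nitronate of 6 | O=C1C(C)=CC[C@H](C(C)=C)[C@@H]1C(C)(C)C=[N+]([O-])[O-].[Na+] | intermediate
8 | 2-methyl-2-[(1R,6S)-3-methyl-2-oxo-6-(prop-1-en-2-yl)cyclohex-3-en-1-yl]propanal | O=C1C(C)=CC[C@H](C(C)=C)[C@@H]1C(C)(C)C=O | intermediate
9 | (4aS,5S,8aR)-7-hydroxy-2,5,8,8-tetramethyl-1-oxo-1,4,4a,5,6,7,8,8a-octahydronaphthalen-5-yl trifluoroacetate (C7 epimers) | O=C1C(C)=CC[C@H]2[C@@H]1C(C)(C)C(O)C[C@]2(C)OC(=O)C(F)(F)F | intermediate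
10 | (4aS,5S,8aR)-5,7-dihydroxy-2,5,8,8-tetramethyl-4a,5,6,7,8,8a-hexahydronaphthalen-1(4H)-one (cis-fused, C7 epimers) | O=C1C(C)=CC[C@H]2[C@@H]1C(C)(C)C(O)C[C@]2(C)O | intermediate
11 | O-phenyl thionocarbonate of the C7 hydroxyl of 10 | O=C1C(C)=CC[C@H]2[C@@H]1C(C)(C)C(OC(=S)Oc3ccccc3)C[C@]2(C)O | intermediate
12 | (4aS,5S,8aR)-5-hydroxy-2,5,8,8-tetramethyl-4a,5,6,7,8,8a-hexahydronaphthalen-1(4H)-one | O=C1C(C)=CC[C@H]2[C@@H]1C(C)(C)CC[C@]2(C)O | intermediate
13 | (4aS,5S,8aR)-2,5,8,8-tetramethyl-5-(triethylsilyloxy)-4a,5,6,7,8,8a-hexahydronaphthalen-1(4H)-one | O=C1C(C)=CC[C@H]2[C@@H]1C(C)(C)CC[C@]2(C)O[Si](CC)(CC)CC | intermediate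
14 | (2E,6E)-farnesol | CC(C)=CCC/C(C)=C/CC/C(C)=C/CO | starting material
15 | (2E,6E)-farnesyl methyl carbonate | CC(C)=CCC/C(C)=C/CC/C(C)=C/COC(=O)OC | intermediate
16 | (2E,6S,7S,10S)-6,7:10,11-diepoxy-3,7,11-trimethyldodec-2-en-1-yl methyl carbonate | CC1(C)O[C@H]1CC[C@]2(C)O[C@H]2CC/C(C)=C/COC(=O)OC | intermediate
17 | methyl (3E,7S,8S,11S)-7,8:11,12-diepoxy-4,8,12-trimethyltridec-3-enoate | CC1(C)O[C@H]1CC[C@]2(C)O[C@H]2CC/C(C)=C/CC(=O)OC | intermediate
18 | O-methyl lactonium triflate of 19 | C[O+]=C1C[C@H]2[C@]3(C)CC[C@H](O[Si](C)(C)C)C(C)(C)O[C@H]3CC[C@]2(C)O1.[O-]S(=O)(=O)C(F)(F)F | intermediate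
19 | trans-fused γ-lactone of [(3S,5aS,6S,7S,9aS)-7-hydroxy-2,2,5a,7-tetramethyl-3-(trimethylsilyloxy)decahydro-1-benzoxepin-6-yl]acetic acid | O=C1C[C@H]2[C@]3(C)CC[C@H](O[Si](C)(C)C)C(C)(C)O[C@H]3CC[C@]2(C)O1 | intermediate
20 | (3S,5aS,6S,7S,9aS)-6-(2-hydroxyethyl)-2,2,5a,7-tetramethyldecahydro-1-benzoxepine-3,7-diol | OCC[C@H]1[C@]2(C)CC[C@H](O)C(C)(C)O[C@H]2CC[C@]1(C)O | intermediate
21 | tris-triethylsilyl ether of 20 | CC[Si](CC)(CC)OCC[C@H]1[C@]2(C)CC[C@H](O[Si](CC)(CC)CC)C(C)(C)O[C@H]2CC[C@]1(C)O[Si](CC)(CC)CC | intermediate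
22 | 2-[(3S,5aS,6S,7S,9aS)-2,2,5a,7-tetramethyl-3,7-bis(triethylsilyloxy)decahydro-1-benzoxepin-6-yl]ethanol | OCC[C@H]1[C@]2(C)CC[C@H](O[Si](CC)(CC)CC)C(C)(C)O[C@H]2CC[C@]1(C)O[Si](CC)(CC)CC | intermediate
23 | (3S,5aS,6S,7S,9aS)-6-(2-iodoethyl)-2,2,5a,7-tetramethyl-3,7-bis(triethylsilyloxy)decahydro-1-benzoxepine | ICC[C@H]1[C@]2(C)CC[C@H](O[Si](CC)(CC)CC)C(C)(C)O[C@H]2CC[C@]1(C)O[Si](CC)(CC)CC | intermediate
24 | primary alkyllithium from 23 | [Li]CC[C@H]1[C@]2(C)CC[C@H](O[Si](CC)(CC)CC)C(C)(C)O[C@H]2CC[C@]1(C)O[Si](CC)(CC)CC | intermediate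
25 | alkylcerium dichloride from 24 | Cl[Ce](Cl)CC[C@H]1[C@]2(C)CC[C@H](O[Si](CC)(CC)CC)C(C)(C)O[C@H]2CC[C@]1(C)O[Si](CC)(CC)CC | intermediate
26 | tertiary allylic alcohol (C1 epimers), tris-triethylsilyl ether | CC1=CC[C@H]2[C@@H](C1(O)CC[C@H]3[C@]4(C)CC[C@H](O[Si](CC)(CC)CC)C(C)(C)O[C@H]4CC[C@]3(C)O[Si](CC)(CC)CC)C(C)(C)CC[C@]2(C)O[Si](CC)(CC)CC | intermediate
27 | (3S,4aS,5S,8aR)-3-bromo-1-(2-{benzoxepinyl}ethyl)-2,5,8,8-tetramethyl-5-(triethylsilyloxy)-3,4,4a,5,6,7,8,8a-octahydronaphthalene, bis-silylated left half as in 23 | CC1=C(CC[C@H]2[C@]3(C)CC[C@H](O[Si](CC)(CC)CC)C(C)(C)O[C@H]3CC[C@]2(C)O[Si](CC)(CC)CC)[C@@H]2[C@H](C[C@@H]1Br)[C@@](C)(O[Si](CC)(CC)CC)CCC2(C)C | intermediate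
28 | 2,3-dimethylbut-2-ene | CC(C)=C(C)C | starting material
29 | 2-methoxyprop-2-yl hydroperoxide | COC(C)(C)OO | intermediate
30 | (3R)-3-[(2-methoxypropan-2-yl)peroxy] analogue of 27 | CC1=C(CC[C@H]2[C@]3(C)CC[C@H](O[Si](CC)(CC)CC)C(C)(C)O[C@H]3CC[C@]2(C)O[Si](CC)(CC)CC)[C@@H]2[C@H](C[C@H]1OOC(C)(C)OC)[C@@](C)(O[Si](CC)(CC)CC)CCC2(C)C | intermediate
31 | (3S,5aS,6S,7S,9aS)-6-{2-[(3R,4aS,5S,8aR)-3-hydroperoxy-5-hydroxy-2,5,8,8-tetramethyl-3,4,4a,5,6,7,8,8a-octahydronaphthalen-1-yl]ethyl}-2,2,5a,7-tetramethyldecahydro-1-benzoxepine-3,7-diol | CC1=C(CC[C@H]2[C@]3(C)CC[C@H](O)C(C)(C)O[C@H]3CC[C@]2(C)O)[C@@H]2[C@H](C[C@H]1OO)[C@@](C)(O)CCC2(C)C | target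

**Step count and risks**

Total step count: 18 (6 for rings C/D, 7 for rings A/B, 1 reagent preparation, 4 from the union to the target).
Longest linear sequence: 11 steps (steps 7–13, 14, 15, 17, 18, from farnesol).

Steps most likely to fail:

Step 17. The allylic bromide may ionise to the ring C allyl cation before bimolecular attack, so that oxygen is delivered with retention on the α face, or the peroxide anion may act as a base and eliminate HBr across C3–C4. Fallback, setting out from 27: the elimination is made deliberate (DBU, toluene, rt) to give the ring C 1,3-diene F1. A Mukaiyama–Isayama hydroperoxysilylation (cobalt bis(2,2,6,6-tetramethylheptane-3,5-dionate) Co(C11H19O2)2 as catalyst, O2, Et3SiH, 1,2-dichloroethane) should transfer a hydrogen atom to C4 and trap the allyl radical with O2 at its less hindered terminus C3, giving triethylsilyl peroxide F2. Face selectivity of the oxygen capture is not secured, so the C3 epimers would have to be separated. The conditions of step 18 then remove all four silyl groups and come back to the route at 31.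

Step 3. The tertiary cation may lose a proton or suffer a hydride shift before it is captured, and acid-promoted enolisation may epimerise C8a. Fallback, setting out from 8: a concerted type 2 carbonyl-ene cyclization (Me2AlCl, CH2Cl2, −78 °C) closes the same C6–C7 bond without a free cation and gives homoallylic alcohol F3 with an exocyclic methylene group at C5. Epoxidation of this alkene from the convex α face (mCPBA, NaHCO3, CH2Cl2, 0 °C) gives spiro-epoxide F4. LiAlH4 opens the epoxide at CH2 and reduces the ketone to triol F5, and MnO2 reoxidises only the allylic alcohol, which comes back to the route at 10.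

Step 1. The enolate may abstract a proton from the allylic methyl groups of the nitroalkene instead of adding to it, and the facial selectivity of the protonation may erode through proton exchange. Fallback, setting out from 1 and 2: LiN(iPr)2 and Me3SiCl give trimethylsilyl dienol ether F6. A SnCl4-promoted Mukaiyama–Michael addition to 2 (CH2Cl2, −78 °C) with aqueous work-up hydrolyses the silyl nitronate in the same pot (Nef) to trans keto aldehyde F7. Soft enolisation (Me3SiOTf, Et3N) gives dienol ether F8, which is protonated under kinetic control on fluoride release (TBAF, AcOH, THF, −78 °C) and comes back to the route at 8.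

Further compounds
F1 | step 17 | ring C 1,3-diene (C1=C2, C3=C4), tris-triethylsilyl ether | CC1=C(CC[C@H]2[C@]3(C)CC[C@H](O[Si](CC)(CC)CC)C(C)(C)O[C@H]3CC[C@]2(C)O[Si](CC)(CC)CC)[C@@H]2[C@H](C=C1)[C@@](C)(O[Si](CC)(CC)CC)CCC2(C)C
F2 | step 17 | (3R)-3-(triethylsilylperoxy) compound, tris-triethylsilyl ether | CC1=C(CC[C@H]2[C@]3(C)CC[C@H](O[Si](CC)(CC)CC)C(C)(C)O[C@H]3CC[C@]2(C)O[Si](CC)(CC)CC)[C@@H]2[C@H](C[C@H]1OO[Si](CC)(CC)CC)[C@@](C)(O[Si](CC)(CC)CC)CCC2(C)C
F3 | step 3 | (4aS,8aR)-7-hydroxy-2,8,8-trimethyl-5-methylidene-4a,5,6,7,8,8a-hexahydronaphthalen-1(4H)-one | O=C1C(C)=CC[C@H]2[C@@H]1C(C)(C)C(O)CC2=C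
F4 | step 3 | spiro-epoxide of F3 (oxygen on the α face) | O=C1C(C)=CC[C@H]2[C@@H]1C(C)(C)C(O)C[C@@]23CO3
F5 | step 3 | (4aS,5S,8aR)-2,5,8,8-tetramethyl-1,4,4a,5,6,7,8,8a-octahydronaphthalene-1,5,7-triol | OC1C(C)=CC[C@H]2[C@@H]1C(C)(C)C(O)C[C@]2(C)O
F6 | step 1 | trimethylsilyl C1–C6 dienol ether of carvone | CC1=CC[C@@H](C=C1O[Si](C)(C)C)C(C)=C
F7 | step 1 | trans keto aldehyde, 2-methyl-2-[(1S,6S)-3-methyl-2-oxo-6-(prop-1-en-2-yl)cyclohex-3-en-1-yl]propanal | O=C1C(C)=CC[C@H](C(C)=C)[C@H]1C(C)(C)C=O
F8 | step 1 | trimethylsilyl dienol ether of F7 | CC1=CC[C@H](C(C)=C)C(C(C)(C)C=O)=C1O[Si](C)(C)C
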